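**Strategy.** The cyclohexenone (ring C1(=O)–C2=C3–C4(OMe)–C5H2–C6; side chain C8H(Me)–C7(=O)Ar on C6) is cut at C3–C4 and C5–C6. The key step exploits the cis 1,3-relationship between the C4 oxygen and the C6 side chain: that oxygen is first carried as a vinyl ether on the C7 carbinol, so that one tin radical chain closes an oxane ring (C6 to C5) and then the carbocycle (C4 to C3) on a β-stannyl enone, expelling Bu3Sn. The precursor is an acyclic α-bromo ketone; its C7 and C8 centres come from one catalytic crotylboration and relay C6 and C4. Oxidative cleavage of the benzylic ether then frees the aryl ketone and the C4 hydroxyl, which is methylated.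

Key step: step 9

Remark: atom labels C1–C8 are those of the overview; the C6 configuration in compounds 11–20 is inconsequential because C6 becomes a planar radical in step 9, and in step 1 the catalyst antipode that delivers the 1R carbinol is the one to use (assumed to be the R catalyst).

Step 1
Reactants: 1 3,4-dimethoxybenzaldehyde; 2 (Z)-crotylboronic acid pinacol ester
Product: 4 (1R,2S)-1-(3,4-dimethoxyphenyl)-2-methylbut-3-en-1-ol, via borate ester 3 (not isolated)
Conditions: (R)-TRIP [(R)-3,3'-bis(2,4,6-triisopropylphenyl)-1,1'-binaphthyl-2,2'-diyl hydrogen phosphate] (5 mol%), PhMe, −30 °C; aqueous work-up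
Reagents that add atoms: none
Why: Chiral phosphoric acid-catalysed crotylboration through a closed chair transition state, so the Z alkene should give the syn pair while the catalyst selects the aldehyde face, setting C7 (R) and C8 (S) together.

Step 2
Reactants: 4 (1R,2S)-1-(3,4-dimethoxyphenyl)-2-methylbut-3-en-1-ol
Product: 6 (1R,2S)-1-(3,4-dimethoxyphenyl)-2-methylbutane-1,4-diol, via organoborane 5 (not isolated)
Conditions: 9-BBN (2.5 equiv), THF, 0 °C to rt; then NaOH, H2O2, 0 °C
Reagents that add atoms: hydrogen peroxide, OO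
Why: Anti-Markovnikov hydroboration–oxidation of the terminal alkene (the free hydroxyl consumes one equivalent of borane as a borinate) touches no stereocentre.

Step 3
Reactants: 6 (1R,2S)-1-(3,4-dimethoxyphenyl)-2-methylbutane-1,4-diol
Product: 8 (4S,5R)-5-(3,4-dimethoxyphenyl)-4-methyloxolan-2-one, via lactol 7 (not isolated)
Conditions: TEMPO (10 mol%), PhI(OAc)2 (2.5 equiv), CH2Cl2, rt
Reagents that add atoms: none
Why: Oxoammonium (TEMPO) oxidation of the primary alcohol, lactol closure and further oxidation should give the cis γ-lactone, the slower-reacting benzylic alcohol being captured as the ring oxygen.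

Step 4
Reactants: 8 (4S,5R)-5-(3,4-dimethoxyphenyl)-4-methyloxolan-2-one; 9 allyl bromide
Product: 11 (3S,4S,5R)-5-(3,4-dimethoxyphenyl)-4-methyl-3-(prop-2-en-1-yl)oxolan-2-one, via lithium enolate 10 (not isolated)
Conditions: LiN(i-Pr)2, THF, −78 °C; then 9, −78 to −40 °C
Reagents that add atoms: none
Why: Lactone enolate alkylation should occur anti to the C8 methyl, although the C6 configuration formed here is erased in step 9.

Step 5
Reactants: 11 (3S,4S,5R)-5-(3,4-dimethoxyphenyl)-4-methyl-3-(prop-2-en-1-yl)oxolan-2-one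
Product: 12 (2S,3S,4R)-4-(3,4-dimethoxyphenyl)-4-hydroxy-N-methoxy-N,3-dimethyl-2-(prop-2-en-1-yl)butanamide
Conditions: MeNH(OMe)·HCl, AlMe3, CH2Cl2, 0 °C to rt; aq. KNaC4H4O6; used without delay
Reagents that add atoms: N,O-dimethylhydroxylamine hydrochloride, CNOC.Cl
Why: Aluminium amide aminolysis of the lactone (N-methoxy-N-methylamide formation) frees the C7 hydroxyl for the tether and touches no stereocentre.

Step 6
Reactants: 12 (2S,3S,4R)-4-(3,4-dimethoxyphenyl)-4-hydroxy-N-methoxy-N,3-dimethyl-2-(prop-2-en-1-yl)butanamide; 13 butyl vinyl ether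
Product: 14 (2S,3S,4R)-4-(3,4-dimethoxyphenyl)-4-(ethenyloxy)-N-methoxy-N,3-dimethyl-2-(prop-2-en-1-yl)butanamide
Conditions: Pd(OCOCF3)2 (5 mol%), 4,7-diphenyl-1,10-phenanthroline (5 mol%), Et3N, neat 13, 60 °C, air
Reagents that add atoms: none
Why: Palladium-catalysed transfer vinylation (transetherification) of the secondary alcohol places the two-carbon unit C4=C5 on the C7 oxygen and blocks relactonisation.

Step 7
Reactants: 14 (2S,3S,4R)-4-(3,4-dimethoxyphenyl)-4-(ethenyloxy)-N-methoxy-N,3-dimethyl-2-(prop-2-en-1-yl)butanamide; 15 (E)-1,2-bis(tributylstannyl)ethene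
Product: 18 (1E,4S,5S,6R)-6-(3,4-dimethoxyphenyl)-6-(ethenyloxy)-5-methyl-4-(prop-2-en-1-yl)-1-(tributylstannyl)hex-1-en-3-one, via stannylvinyllithium 16 (not isolated), via lithium hemiaminal 17 (not isolated)
Conditions: 15, n-BuLi, THF, −78 °C; then 14, −78 to −40 °C; cold aqueous work-up
Reagents that add atoms: none
Why: Weinreb ketone synthesis, in which tin–lithium exchange gives the E vinyllithium and the chelated adduct collapses only on work-up, so the E enone should form without over-addition.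

Step 8
Reactants: 18 (1E,4S,5S,6R)-6-(3,4-dimethoxyphenyl)-6-(ethenyloxy)-5-methyl-4-(prop-2-en-1-yl)-1-(tributylstannyl)hex-1-en-3-one
Product: 20 (1E,5R,6R)-4-bromo-6-(3,4-dimethoxyphenyl)-6-(ethenyloxy)-5-methyl-4-(prop-2-en-1-yl)-1-(tributylstannyl)hex-1-en-3-one (both C4 epimers), via lithium dienolate 19 (not isolated)
Conditions: LiN(i-Pr)2, THF, −78 °C; then CBr4, −78 °C
Reagents that add atoms: tetrabromomethane, BrC(Br)(Br)Br
Why: Kinetic deprotonation at C6 (the only enolisable site) and electrophilic bromination of the cross-conjugated enolate with CBr4, which should leave the vinyl–tin bond intact, give the radical precursor.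

Step 9
Reactants: 20 (1E,5R,6R)-4-bromo-6-(3,4-dimethoxyphenyl)-6-(ethenyloxy)-5-methyl-4-(prop-2-en-1-yl)-1-(tributylstannyl)hex-1-en-3-one
Product: 24 (1R,3R,4S,5R)-3-(3,4-dimethoxyphenyl)-4-methyl-5-(prop-2-en-1-yl)-2-oxabicyclo[3.3.1]non-7-en-6-one, via α-keto radical 21 (not isolated), via 2-oxanyl radical 22 (not isolated), via β-stannyl radical 23 (not isolated)
Conditions: (Bu3Sn)2 (20 mol%), PhH (0.01 M), hν (sunlamp), 40 °C
Reagents that add atoms: none
Why: Proposed new method: Bu3Sn• takes bromine from 20; the electrophilic tertiary α-keto radical 21 adds through C6 to the unsubstituted carbon C5 of the electron-rich vinyl ether (6-endo-trig, oxane ring), the nucleophilic 2-oxanyl radical 22 then adds through C4 to the tin-bearing β-carbon C3 of the enone (6-endo-trig, carbocycle), and β-scission of the C3–Sn bond in 23 restores the C2=C3 enone and returns Bu3Sn• to the chain. The closest known reaction types are tandem radical cyclizations of α-halo carbonyl compounds, endo closures of carbon radicals on enol ethers and enamides that give the heteroatom-stabilised radical, and the addition–fragmentation of alkyl radicals on β-stannyl acrylates; their union in one bridging annulation has not been shown. C6 is controlled by the C7 and C8 centres: in the chair of the forming oxane the C7 aryl group is equatorial, the cis C8 methyl therefore axial, and only the C6 epimer with the acyl group axial and anti to that methyl (allyl equatorial) can reach C3 without a syn-diaxial aryl group. C4 is controlled by the ring itself, since the one-carbon bridge C5 forces the new C4–C3 bond to be axial and cis to the acyl group, which places the C4 oxygen cis to the C8 side chain. The step needs endo regioselectivity in both closures and ring closure faster than capture of 22 by the allyl group: polarity matching (electrophilic radical on the terminal enol ether carbon, nucleophilic α-oxy radical on the enone β-carbon), the axial preference of 2-oxanyl radicals, high dilution and the absence of a hydride donor should secure this.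

Step 10
Reactants: 24 (1R,3R,4S,5R)-3-(3,4-dimethoxyphenyl)-4-methyl-5-(prop-2-en-1-yl)-2-oxabicyclo[3.3.1]non-7-en-6-one
Product: 27 (4R,6R)-6-[(2S)-1-(3,4-dimethoxyphenyl)-1-oxopropan-2-yl]-4-hydroxy-6-(prop-2-en-1-yl)cyclohex-2-en-1-one, via oxocarbenium ion 25 (not isolated), via hemiketal 26 (not isolated)
Conditions: DDQ, CH2Cl2/H2O (pH 7), 0 °C to rt
Reagents that add atoms: water, O
Why: Oxidative cleavage of a 3,4-dimethoxybenzylic ether by hydride abstraction from the axial C7–H, hydration and hemiketal opening should give the aryl ketone and the C4 alcohol, erasing C7 and leaving C4, C6 and C8 untouched.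

Step 11
Reactants: 27 (4R,6R)-6-[(2S)-1-(3,4-dimethoxyphenyl)-1-oxopropan-2-yl]-4-hydroxy-6-(prop-2-en-1-yl)cyclohex-2-en-1-one
Product: 28 (4R,6R)-6-[(2S)-1-(3,4-dimethoxyphenyl)-1-oxopropan-2-yl]-4-methoxy-6-(prop-2-en-1-yl)cyclohex-2-en-1-one
Conditions: Me3OBF4, 1,8-bis(dimethylamino)naphthalene, CH2Cl2, rt
Reagents that add atoms: trimethyloxonium tetrafluoroborate, C[O+](C)C.F[B-](F)(F)F
Why: O-Methylation with a trialkyloxonium salt and a hindered non-enolising base should methylate the C4 hydroxyl without epimerising C8 next to the aryl ketone.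

Compound list
1 | 3,4-dimethoxybenzaldehyde | COc1ccc(C=O)cc1OC | starting material
2 | (Z)-crotylboronic acid pinacol ester, 2-[(2Z)-but-2-en-1-yl]-4,4,5,5-tetramethyl-1,3,2-dioxaborolane | C/C=C\CB1OC(C)(C)C(C)(C)O1 | starting material
3 | borate ester, 2-{[(1R,2S)-1-(3,4-dimethoxyphenyl)-2-methylbut-3-en-1-yl]oxy}-4,4,5,5-tetramethyl-1,3,2-dioxaborolane (not isolated) | C=C[C@H](C)[C@H](c1ccc(OC)c(OC)c1)OB1OC(C)(C)C(C)(C)O1 | intermediate
4 | (1R,2S)-1-(3,4-dimethoxyphenyl)-2-methylbut-3-en-1-ol (syn) | C=C[C@H](C)[C@H](c1ccc(OC)c(OC)c1)O | intermediate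
5 | organoborane, 9-{(3S,4R)-4-(3,4-dimethoxyphenyl)-3-methyl-4-[(9-borabicyclo[3.3.1]nonan-9-yl)oxy]butyl}-9-borabicyclo[3.3.1]nonane (not isolated) | C1CCC2CCCC1B2CC[C@H](C)[C@H](c1ccc(OC)c(OC)c1)OB1C2CCCC1CCC2 | intermediate
6 | (1R,2S)-1-(3,4-dimethoxyphenyl)-2-methylbutane-1,4-diol | OCC[C@H](C)[C@H](c1ccc(OC)c(OC)c1)O | intermediate
7 | lactol, (4S,5R)-5-(3,4-dimethoxyphenyl)-4-methyloxolan-2-ol, both anomers (not isolated) | OC1C[C@H](C)[C@H](c2ccc(OC)c(OC)c2)O1 | intermediate
8 | (4S,5R)-5-(3,4-dimethoxyphenyl)-4-methyloxolan-2-one (cis lactone) | O=C1C[C@H](C)[C@H](c2ccc(OC)c(OC)c2)O1 | intermediate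
9 | allyl bromide | C=CCBr | starting material
10 | lithium enolate of 8, lithium (4S,5R)-5-(3,4-dimethoxyphenyl)-4-methyl-4,5-dihydrofuran-2-olate (not isolated) | [Li]OC1=C[C@H](C)[C@H](c2ccc(OC)c(OC)c2)O1 | intermediate
11 | (3S,4S,5R)-5-(3,4-dimethoxyphenyl)-4-methyl-3-(prop-2-en-1-yl)oxolan-2-one | O=C1[C@@H](CC=C)[C@H](C)[C@H](c2ccc(OC)c(OC)c2)O1 | intermediate
12 | (2S,3S,4R)-4-(3,4-dimethoxyphenyl)-4-hydroxy-N-methoxy-N,3-dimethyl-2-(prop-2-en-1-yl)butanamide | CON(C)C(=O)[C@@H](CC=C)[C@H](C)[C@H](c1ccc(OC)c(OC)c1)O | intermediate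
13 | butyl vinyl ether | C=COCCCC | starting material
14 | (2S,3S,4R)-4-(3,4-dimethoxyphenyl)-4-(ethenyloxy)-N-methoxy-N,3-dimethyl-2-(prop-2-en-1-yl)butanamide | CON(C)C(=O)[C@@H](CC=C)[C@H](C)[C@H](c1ccc(OC)c(OC)c1)OC=C | intermediate
15 | (E)-1,2-bis(tributylstannyl)ethene | CCCC[Sn](CCCC)(CCCC)/C=C/[Sn](CCCC)(CCCC)CCCC | starting material
16 | stannylvinyllithium, (E)-tributyl(2-lithioethenyl)stannane (not isolated) | [Li]/C=C/[Sn](CCCC)(CCCC)CCCC | intermediate
17 | lithium hemiaminal, chelated tetrahedral adduct of 16 and 14 (not isolated) | CCCC[Sn](CCCC)(CCCC)/C=C/C(O[Li])(N(C)OC)[C@@H](CC=C)[C@H](C)[C@H](c1ccc(OC)c(OC)c1)OC=C | intermediate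
18 | (1E,4S,5S,6R)-6-(3,4-dimethoxyphenyl)-6-(ethenyloxy)-5-methyl-4-(prop-2-en-1-yl)-1-(tributylstannyl)hex-1-en-3-one | CCCC[Sn](CCCC)(CCCC)/C=C/C(=O)[C@@H](CC=C)[C@H](C)[C@H](c1ccc(OC)c(OC)c1)OC=C | intermediate
19 | lithium dienolate of 18, enolised toward C6 (not isolated) | CCCC[Sn](CCCC)(CCCC)/C=C/C(O[Li])=C(CC=C)[C@H](C)[C@H](c1ccc(OC)c(OC)c1)OC=C | intermediate
20 | (1E,5R,6R)-4-bromo-6-(3,4-dimethoxyphenyl)-6-(ethenyloxy)-5-methyl-4-(prop-2-en-1-yl)-1-(tributylstannyl)hex-1-en-3-one, both C4 epimers | CCCC[Sn](CCCC)(CCCC)/C=C/C(=O)C(Br)(CC=C)[C@H](C)[C@H](c1ccc(OC)c(OC)c1)OC=C | intermediate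
21 | α-keto radical, tertiary radical at C6 formed from 20 by loss of bromine (not isolated) | CCCC[Sn](CCCC)(CCCC)/C=C/C(=O)[C](CC=C)[C@H](C)[C@H](c1ccc(OC)c(OC)c1)OC=C | intermediate
22 | 2-oxanyl radical, oxane ring closed (C5–C6 formed), radical at C4 (not isolated) | C=CC[C@](C(=O)/C=C/[Sn](CCCC)(CCCC)CCCC)([C@H](C)[C@H](c1ccc(OC)c(OC)c1)O2)C[CH]2 | intermediate
23 | β-stannyl radical, both rings closed (C3–C4 formed), radical at C2, tin still on C3 (not isolated) | C=CC[C@]1([C@H](C)[C@H](c2ccc(OC)c(OC)c2)O3)C[C@@H]3C([Sn](CCCC)(CCCC)CCCC)[CH]C1=O | intermediate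
24 | (1R,3R,4S,5R)-3-(3,4-dimethoxyphenyl)-4-methyl-5-(prop-2-en-1-yl)-2-oxabicyclo[3.3.1]non-7-en-6-one | C=CC[C@]1([C@H](C)[C@H](c2ccc(OC)c(OC)c2)O3)C[C@@H]3C=CC1=O | intermediate
25 | oxocarbenium ion, cyclic aryl-stabilised cation from 24 by loss of hydride at C7 (not isolated) | C=CC[C@]1([C@H](C)C(c2ccc(OC)c(OC)c2)=[O+]3)C[C@@H]3C=CC1=O | intermediate
26 | hemiketal, water adduct of 25 at C7, either epimer (not isolated) | C=CC[C@]1([C@H](C)C(O)(c2ccc(OC)c(OC)c2)O3)C[C@@H]3C=CC1=O | intermediate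
27 | (4R,6R)-6-[(2S)-1-(3,4-dimethoxyphenyl)-1-oxopropan-2-yl]-4-hydroxy-6-(prop-2-en-1-yl)cyclohex-2-en-1-one | C=CC[C@]1([C@H](C)C(=O)c2ccc(OC)c(OC)c2)C[C@@H](O)C=CC1=O | intermediate
28 | (4R,6R)-6-[(2S)-1-(3,4-dimethoxyphenyl)-1-oxopropan-2-yl]-4-methoxy-6-(prop-2-en-1-yl)cyclohex-2-en-1-one | C=CC[C@]1([C@H](C)C(=O)c2ccc(OC)c(OC)c2)C[C@@H](OC)C=CC1=O | target

Total step count: 11. Longest linear sequence: 11 steps (1 to 28).

Steps most likely to fail

1. Step 9 (Proposed new method). The first closure may give mainly the C6 epimer that cannot bridge, the 2-oxanyl radical may be intercepted by the allyl group in a 5-exo closure, or ipso attack on the tin-bearing carbon may be too slow to carry the chain. Fallback with known chemistry, a hydride-terminated tandem radical cyclization on a terminal ynone, setting out from 14 and coming back at 24: 14 is treated with LiC≡CSiMe3 (THF, −78 °C, Weinreb ketone synthesis) to give (4S,5S,6R)-6-(3,4-dimethoxyphenyl)-6-(ethenyloxy)-5-methyl-4-(prop-2-en-1-yl)-1-(trimethylsilyl)hex-1-yn-3-one F1. Kinetic enolisation with LiN(i-Pr)2 and bromination with CBr4 (−78 °C) give (5R,6R)-4-bromo-6-(3,4-dimethoxyphenyl)-6-(ethenyloxy)-5-methyl-4-(prop-2-en-1-yl)-1-(trimethylsilyl)hex-1-yn-3-one F2. Bu4NF buffered with AcOH (THF, 0 °C) removes the silyl group to give (5R,6R)-4-bromo-6-(3,4-dimethoxyphenyl)-6-(ethenyloxy)-5-methyl-4-(prop-2-en-1-yl)hex-1-yn-3-one F3. Slow addition of Bu3SnH with AIBN in dilute PhH at 80 °C should then give 24 by 6-endo-trig closure on the vinyl ether, 6-endo-dig addition of the oxanyl radical to the ynone β-carbon and hydrogen transfer to the vinyl radical, under the same conformational control.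

2. Step 6. The γ-hydroxy amide may relactonise to 11 with loss of the amine under the warm basic conditions, and the palladium catalyst may isomerise the allyl group. Fallback by acetal formation and elimination in place of transetherification, from 12 back to 14: 12 is treated with ethyl vinyl ether and pyridinium p-toluenesulfonate (CH2Cl2, 0 °C) to give the mixed acetal (2S,3S,4R)-4-(3,4-dimethoxyphenyl)-4-(1-ethoxyethoxy)-N-methoxy-N,3-dimethyl-2-(prop-2-en-1-yl)butanamide F4 (both acetal epimers), which should lose ethanol as its silyl ether on treatment with Me3SiOTf and Et3N (CH2Cl2, 0 °C) to give 14.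

3. Step 10. Hydride abstraction may be slow in the bridged ether, the hydroxy ketone may close back to the hemiketal, or acid formed during the oxidation may epimerise C8. Fallback by alkylative ring opening in place of oxidation, from 24 to 28, bypassing 27: Me3OBF4 (CH2Cl2, 0 °C) should methylate the ring oxygen, the oxonium ion ionises at the benzylic carbon C7 and water captures the cation to give (4R,6R)-6-[(2S)-1-(3,4-dimethoxyphenyl)-1-hydroxypropan-2-yl]-4-methoxy-6-(prop-2-en-1-yl)cyclohex-2-en-1-one F5 (either C7 epimer); Dess–Martin oxidation of the benzylic alcohol then gives 28.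

Further compounds
F1 | step 9 | (4S,5S,6R)-6-(3,4-dimethoxyphenyl)-6-(ethenyloxy)-5-methyl-4-(prop-2-en-1-yl)-1-(trimethylsilyl)hex-1-yn-3-one | C[Si](C)(C)C#CC(=O)[C@@H](CC=C)[C@H](C)[C@H](c1ccc(OC)c(OC)c1)OC=C
F2 | step 9 | (5R,6R)-4-bromo-6-(3,4-dimethoxyphenyl)-6-(ethenyloxy)-5-methyl-4-(prop-2-en-1-yl)-1-(trimethylsilyl)hex-1-yn-3-one, both C4 epimers | C[Si](C)(C)C#CC(=O)C(Br)(CC=C)[C@H](C)[C@H](c1ccc(OC)c(OC)c1)OC=C
F3 | step 9 | (5R,6R)-4-bromo-6-(3,4-dimethoxyphenyl)-6-(ethenyloxy)-5-methyl-4-(prop-2-en-1-yl)hex-1-yn-3-one, both C4 epimers | C#CC(=O)C(Br)(CC=C)[C@H](C)[C@H](c1ccc(OC)c(OC)c1)OC=C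
F4 | step 6 | (2S,3S,4R)-4-(3,4-dimethoxyphenyl)-4-(1-ethoxyethoxy)-N-methoxy-N,3-dimethyl-2-(prop-2-en-1-yl)butanamide, both acetal epimers | CON(C)C(=O)[C@@H](CC=C)[C@H](C)[C@H](c1ccc(OC)c(OC)c1)OC(C)OCC
F5 | step 10 | (4R,6R)-6-[(2S)-1-(3,4-dimethoxyphenyl)-1-hydroxypropan-2-yl]-4-methoxy-6-(prop-2-en-1-yl)cyclohex-2-en-1-one, either C7 epimer | C=CC[C@]1([C@H](C)C(O)c2ccc(OC)c(OC)c2)C[C@@H](OC)C=CC1=O
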